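If your hunch is that you will be waiting on the gas, the quick number follows from that.

| flask | starting material | gas | free catalyst | time |
|---|---|---|---|---|
| north-west | 0.050 M | 4.0 mM (held) | 1.2 mM | 12 h |
| south-east | 0.050 M | 4.0 mM (held) | 1.2 mM | 25 h |

1. which of these there is most of at the end, counted by the starting material in it, north-west (product / catalyst intermediate C / catalyst intermediate B / starting material)
2. which of these there is most of at the end, counted by the starting material in it, south-east (product / catalyst intermediate C / catalyst intermediate B / starting material)
3. how much there is at the end of the one of these that leads, in percent of the starting material charged: north-west
4. how much there is at the end of the one of these that leads, in percent of the starting material charged: south-east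

    reagent + free catalyst → catalyst intermediate A (k1 = 2500 /M/h)
    starting material + catalyst intermediate A → catalyst intermediate B (k2 = 150 /M/h)
    catalyst intermediate B → by-product + catalyst intermediate C (k3 = 540 /h)
    catalyst intermediate C ⇌ free catalyst + product (K4 = 0.14 M, k4 = 2.6 /h)
    gas ⇌ reagent, rate k5*(csat - [reagent]) (k5 = 0.35 /h, csat = 4.0 mM)
    2 starting material → homo dimer (k6 = 0.12 /M/h)

Follow one molecule of starting material. It can enter the catalyst loop, which uses one reagent per product and can draw at most 1.40 mM/h of reagent from the gas. Or it can go to the homo dimer, which takes two molecules per turn with 0.12 /M/h. Call the even-fork concentration the c(starting material) at which the two routes draw alike at that ceiling: 76.4 mM. With the loop held at that ceiling, the dimer's chance at any moment is the square of c(starting material) over the sum of that square and the square of the even-fork concentration; its complement is the selectivity for the loop. The charge of 0.050 M lies below it, so the dimer's chance starts at 30.0%.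

With the loop at its ceiling, north-west makes at most 33.6% product in 12 h. Midway c(starting material) is then 38.0 mM, the dimer's chance there is 19.8%, and so I reckon 58.1% starting material remains north-west and leads. South-east, by the same recipe, product reaches at most 70.0%, and I take it to lead there.

The forecast differs from my figures: starting material leading north-west at 65%, product leading south-east at 51%. It takes the loop at 1.14 mM/h at the start, and says: “I treated the intermediates as quasi-steady”.

| Leader | By hand | Forecast | Simulation |
|---|---|---|---|
| north-west, starting material | 58.1% | 65% | 64.8% |
| south-east, product | 70.0% | 51% | 51.4% |

South-east, the passage of gas into reagent ran steadily, with 11% of its turnover done after 2.50 h, and the capture of starting material by catalyst intermediate A had 50% of its turnover done after 12.5 h. For the forecast's 34% starting material south-east to stand 6 points off, the reading would have to move to 22.2 h or 28.0 h. North-west made 1.02 mM/h of product on average, less than my ceiling, and that reading puts the even-fork concentration at 65.0 mM.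

Now read the south-east flask at 4.0 d: with that even-fork concentration, averaging the dimer's chance from the charge down to nothing by Simpson's rule gives 14.8% dimer, so 85.2% product. That flask gives 85.4% product, with 0% starting material left.

The rate constants stand for no real mixture; what happens was integrated by code.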